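Start from the amber run, this same flask followed up to 8.00 h. From 2.50 h on, its substrate stands near 46.2% and its target near 38.0%.

common to all: substrate 0.031 M (in portions, 2)

| run | gas | remark | time |
|---|---|---|---|
| amber | 8 mM (held) | the very flask that is asked about, followed so far; portions every 50 min |  |
| flask | 8.0 mM (held) | the portions of substrate follow each other after 50 min, the first at the start | 15 h |

amber run (percent of the substrate charged)

| time / h | target / % | substrate / % |
|---|---|---|
| 1.00 | 30.5 | 65.3 |
| 2.50 | 39.3 | 46.4 |
| 5.00 | 37.2 | 45.7 |
| 8.00 | 37.4 | 46.5 |

(readings scatter by 1 percentage point)

- the numbers in the tables scatter with a standard deviation of 1 percentage point
- at the start none of the gas is in solution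
- the reaction counts as stopped when no species that holds the substrate changes by six tenths of a point or more over the second half of the time

1. at 15 h, what has stopped the reaction, if anything has (forward and back rates have come level / all of the substrate has reacted / it is still moving)
2. how much target there is at 15 h, in percent of the substrate charged

Two things in the amber run seem not to fit. Target reached 30.5% by 1.00 h, and 46.2% of the substrate is still there with gas held at 8 mM, yet the readings move only within their scatter after 2.50 h.

To clear this up, divide the forward rate by the back rate, so that time drops out. Assume that the forward rate follows the substrate and a steady reagent fed by the gas. Assume too that each reacted substrate leaves a by-product, and that the back rate follows the target, taken as a steady share of what is gone, times that by-product. Take the plateau as the point where that ratio is one. With a the share of substrate left, l the share gone and c the charge, a quantity without time stands there, the balance quotient Q, an apparent equilibrium constant, here read off the amber run: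

Q = l · l · c / a = 19.4 mM

The flask has the amber charge, so my reckoning keeps the same a. In the amber run target is 70.6% of what is gone, so I expect the amber plateau, 38.0%, in the flask at 15 h.

The forecast says forward and back rates have come level and 37.8%: “the plateau looks like a balance of forward and back rates”.

In the flask forward and back rates have come level, with 39.0% of target and 46% of substrate left at 15 h. Put into Q, these end values give 19.9 mM.

    2 coupling partner → self-condensation product (k = 0.450 /M/s)
    gas ⇌ coupling partner, rate k2*(csat - [coupling partner]) (kL = 0.00260 /s)
    target ⇌ isomer of the product (K = 0.390, k = 1.70 × 10⁻⁴ /s)
    substrate + coupling partner ⇌ target + released group (K = 4.00, k = 0.110 /M/s)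

In this flask at 15.0 h the step from substrate and coupling partner to target and released group, taken by itself and both ways together, relaxes with a half-life of 0.0700 h, short against 15 h. The by-product assumed above is the released group, at 0.0168 M, and the gas-fed reagent is the coupling partner, at 0.00358 M, made 1.00 times as fast as it is used, each step taken net.

Now take the neighbour flask with 0.019 M of substrate. Hold Q, and solve with a and l making up the whole charge: this gives 37.8% of substrate left and, with the same target share of what is gone, 43.9% of target. The neighbour's run gives 37.4% of substrate and 45.0% of target at 15 h.

Readings and results were generated by integration for an exercise, noise included.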